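At 12 d you read the complex with one exchanged in each flask, well beyond the last earlier reading at 4.00 d.

| flask | starting complex | incoming ligand | leaving ligand | remark | time |
|---|---|---|---|---|---|
| gamma | 26 mM | 13.6 mM | 85 mM | run made earlier |  |
| epsilon | 17 mM | 13.6 mM | 170 mM | run made earlier |  |
| north-east | 17 mM | 13.6 mM | 85.0 mM |  | 12 d |
| north | 17 mM | 20.4 mM | 85.0 mM |  | 12 d |
| east | 17 mM | 25.5 mM | 85.0 mM |  | 12 d |

| run | time / d | complex with one exchanged / % | complex with two exchanged / % | starting complex / % |
|---|---|---|---|---|
| gamma | 0.333 | 16.1 | 0.3 | 84.5 |
| gamma | 0.833 | 20.5 | 0.6 | 79.0 |
| gamma | 1.67 | 28.1 | 0.2 | 71.3 |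
| gamma | 4.00 | 39.3 | 0 | 59.1 |
| epsilon | 0.333 | 12.4 | 0 | 87.0 |
| epsilon | 0.833 | 17.2 | 0.6 | 81.9 |
| epsilon | 1.67 | 24.8 | 0 | 73.7 |
| epsilon | 4.00 | 45.4 | 0 | 53.4 |

(each reading ± 0.5 percentage points)

- complex with one exchanged at the end, in percent of the starting complex charged, for each flask in turn (north-east, north, east)

- the earlier runs were read with a standard deviation of 0.5 percentage points
- no earlier run changes the charge of incoming ligand; that part of a forecast is a guess

Keep a ledger of the incoming ligand, in percent of the starting complex charged. North-east opens with 80.0 % as its allowance A, the charge of incoming ligand over the charge of starting complex. Each exchange books one incoming ligand, so a complex with two exchanged costs two entries, and whatever is unbooked stays in solution.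

Epsilon has the north-east charges of starting complex and incoming ligand, with twice the leaving ligand. At 4.00 d it had booked 45.4 % as complex with one exchanged, while complex with two exchanged read 0 %, inside the scatter. Counting these two read forms, that leaves 35 percentage points of allowance unbooked in epsilon; any further form was not read.

My reckoning commits to a ceiling, not a point: in north-east, incoming ligand is the limiting reagent against starting complex, so complex with one exchanged must stay below A. North opens with 120 % and east with 150 %, so there the ceiling is the 100 % of starting complex, and the surplus can pay for further exchange.

The forecast gives 66 %, 76 % and 79 %, points that my ceiling does not supply, and says of north that “ligand is not limiting”. The flasks give 65.1 % in north-east, 76.1 % in north and 75.3 % in east.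

    complex with one exchanged + incoming ligand ⇌ leaving ligand + complex with two exchanged (K = 68.0, k = 0.111 /M/h)
    leaving ligand → by-product carried off (k = 0.0375 /h)
    complex with two exchanged + incoming ligand ⇌ leaving ligand + complex with three exchanged (K = 39.0, k = 13.7 /M/h)
    starting complex + incoming ligand ⇌ leaving ligand + complex with one exchanged (K = 1.92, k = 3.03 /M/h)
    complex with three exchanged + incoming ligand ⇌ leaving ligand + complex with four exchanged (K = 3.20, k = 0.206 /M/h)

The north-east books close at 12.0 d: complex with one exchanged takes 65.1 %, the complexes with two, three and four exchanged take 12.4 % in ligand entries, and 2.47 % stays unreacted, which returns A. The north books, with the same entries, sum to 120 % against 120 %. The entry for complex with one exchanged in north grows this far because leaving ligand is converted into by-product carried off: north holds 76.1 % complex with one exchanged, and the same run without that conversion holds 18.3 %.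

The earlier runs and the new flask are simulated for substances that don't exist.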